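Target cannot stand above what has left the solid: at 15.0 h the noon run shows 3 % target against 31.0 % dissolved.

| flask | solid substrate | temperature | remark | time |
|---|---|---|---|---|
| noon | 0.10 M | 0 °C | the very flask that is asked about, followed so far |  |
| flask | 0.10 M | 0 °C |  | 8.0 d |

noon run (percent of the solid substrate charged)

| time / h | target / % | solid substrate / % |
|---|---|---|
| 15.0 | 3 | 69 |
| 40.0 | 14 | 32 |
| 72.0 | 28 | 0 |
| 120 | 38 | 1 |

(readings scatter by 1.5 percentage points)

- percent here means solid substrate units held: one side product counts as two
- solid substrate is a solid; its amount is given per volume of the solution
- target that was removed still counts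
- on the list of suspects stand: starting material <-> other conformer; starting material -> target; other conformer -> isomer of the product; other conformer <-> third conformer; third conformer -> third product; other conformer <-> dormant form; solid substrate <-> starting material; starting material + target -> side product
- at the start none of the solid substrate is in solution
- the earlier runs do not show what temperature does; that part of a forecast is a guess

- zeta: at 8.0 d take out 90 % of the target then present, then wait 15 d
- beta: at 8.0 d raise the temperature by 25 K, then wait 15 d
- alpha: change nothing and wait 15 d more

1. target, in percent of the solid substrate first charged, at 8.0 d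
2. what to do for the largest gain in target; "none" if nothing gains more than 2 percentage points (zeta / beta / alpha / none)
3. target present, with what was taken out counted in, in percent of the solid substrate first charged, after zeta
4. target present, with what was taken out counted in, in percent of the solid substrate first charged, after alpha

Build this flask up one process at a time, asking each time for the end state and then for the pace. Take the main step first, starting material to target, with everything in solution: the end state is 100 % target. Add the dissolving: the end state stays, but target is fed at the pace of the solid; the solid reads 0 % at 72.0 h, when target reads 28 %.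

Now add the other suspects, and read them from the pace. Target rises at 0.00438 h⁻¹ between 40.0 h and 72.0 h, then at 0.00208 h⁻¹ up to 120 h, less. Treat this as one first-order fading with constant k, 0.0185 h⁻¹, a half-life of 37.5 h, both read from scattered readings. Target then levels off near 45.2 % and reads 43.3 % at 8.0 d. On this reckoning 54.8 % of the charge stays outside target at 0 °C: call it the stranded share S, the part of the charge not in target when the fading has died out.

| Processes counted | End value of target |
|---|---|
| Main step | 100 % |
| Dissolving added | 100 %, reached later |
| Other suspects added | 45.2 % |

Now weigh the options. Reckon alpha to add 1.9 percentage points, less than the margin of 2 points, so put g3 at 45.2 %. Put g1 there too, as the noon run has no reading of side product to size a saving by. S is far larger than that gain, so choose beta, as a guess, because the earlier runs do not show what temperature does.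

The forecast gave 42 %, g1 43 %, g3 43 % and best none, parting from this choice: “No option reliably gains more than 2 points”.

The flask gives 38.2 %, g1 44.9 %, g3 42.1 % and best beta, with gains of 20 points for beta, 6.7 points for zeta and 3.9 points for alpha.

    starting material ⇌ other conformer (K = 0.990, k = 0.786 h⁻¹, Ea = 74.0 kJ mol⁻¹, ΔH = −51.0 kJ mol⁻¹)
    starting material → target (k = 0.0321 h⁻¹, Ea = 97.0 kJ mol⁻¹)
    other conformer → isomer of the product (k = 0.00508 h⁻¹, Ea = 96.0 kJ mol⁻¹)
    other conformer ⇌ third conformer (K = 2.26, k = 0.00343 h⁻¹, Ea = 101 kJ mol⁻¹, ΔH = −50.0 kJ mol⁻¹)
    third conformer → third product (k = 0.0971 h⁻¹, Ea = 89.0 kJ mol⁻¹)
    other conformer ⇌ dormant form (K = 15.7, k = 0.0267 h⁻¹, Ea = 82.0 kJ mol⁻¹, ΔH = −10.0 kJ mol⁻¹)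
    solid substrate ⇌ starting material, rate k7*(cs7 - [starting material]) while solid is left; crystals form when [starting material] > cs7 (solubility = 46.0 mM, k = 0.0514 h⁻¹)
    starting material + target → side product (k = 0.304 L mol⁻¹ h⁻¹, Ea = 74.0 kJ mol⁻¹)
    (constants at 0 °C)

Against S of 54.8 %, this flask holds 61.8 % outside target at 8.0 d and 52.4 % at 1920 h. Dissolving took the solid to 0 % by 96.0 h, while starting material made target. At 192 h the dormant form in this flask held 30.0 %, far more than the 0.762 % of starting material, and side product held 18.4 %. The neighbour flask with 0.040 M of solid substrate holds 54.3 % outside target at 8.0 d, with dormant form at 31.0 % and side product at 8.97 %.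

All runs are calculated for substances that don't exist.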